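**Retrosynthetic overview**
1. Target 14 ⇒ 2-deoxy dimer 12 by a late C2–O bond formation: face-selective α-hydroxylation of the dienolate of 12 (key step, sets the C2 carbinol).
2. 12 ⇒ Diels–Alder union of dienone 11 (diene C2=C1–C10=C14) with enone 9 (dienophile C4′=C15′); this forms the cyclohexene ring and the spiro centre C4′.
3. 11 ⇐ 9 by Saegusa oxidation; 9 (7-epi-dehydrozaluzanin C) ⇐ 7 by allylic oxidation at C3.
4. 7 (cis-lactone) ⇐ dehydrocostus lactone 1 by inversion of C7: epoxide → bromohydrin → 2-(bromomethyl)butenolide → zinc-mediated transposing protonation.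
5. Ring order: the 5-7-5 skeleton is bought with 1; the lactone fusion is edited first, then the cyclohexene/spiro ring is made, then the C2–O bond.

Assumption: the SMILES is read literally; it encodes cis-fused lactones (H-6 and H-7 cis, C7 R) in both halves, so both halves are 7-epi-dehydrozaluzanin C units and C7 of the commercial trans-lactone 1 (costus root constituent) must be inverted.

**Step 1**
Reactants: 1 dehydrocostus lactone
Product: 2 11β,13-epoxy-11,13-dihydrodehydrocostus lactone
Conditions: t-BuOOH (1.5 equiv), DBU (1.2 equiv), CH2Cl2, 0 °C → rt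
Reagents that add atoms: tert-butyl hydroperoxide, CC(C)(C)OO
Why: Weitz–Scheffer nucleophilic epoxidation attacks only the electron-poor α-methylene lactone (the two unactivated exo-methylenes are inert), and the peroxy enolate closes at C11 on the β-face, anti to the axial H-7 (this centre is erased in step 3).

**Step 2**
Reactants: 2 11β,13-epoxy-11,13-dihydrodehydrocostus lactone
Product: 3 13-bromo-11β-hydroxy-11,13-dihydrodehydrocostus lactone
Conditions: MgBr2·OEt2 (2 equiv), Et2O–CH2Cl2, −20 → 0 °C; then H2O
Reagents that add atoms: magnesium bromide diethyl etherate, [Mg+2].[Br-].[Br-].CCOCC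
Why: Lewis-acid-assisted SN2 opening of the spiro-epoxide by bromide at the primary C13 (the tertiary, carbonyl-bearing C11 is not attacked), so the C11–O bond and its configuration are kept.

**Step 3**
Reactants: 3 13-bromo-11β-hydroxy-11,13-dihydrodehydrocostus lactone
Product: 5 13-bromoguaia-4(15),7(11),10(14)-trien-12,6-olide, via alkoxysulfurane 4 (not isolated)
Conditions: Martin sulfurane Ph2S[OC(CF3)2Ph]2 (1.3 equiv), CH2Cl2, 0 °C → rt
Reagents that add atoms: none
Why: Martin-sulfurane dehydration of the tertiary alcohol by anti E2 loss of H-7α (antiperiplanar to the 11β C–O bond) gives the conjugated tetrasubstituted butenolide in preference to the vinyl bromide, making C7 trigonal.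

**Step 4**
Reactants: 5 13-bromoguaia-4(15),7(11),10(14)-trien-12,6-olide
Product: 7 7-epi-dehydrocostus lactone, via allylzinc bromide 6 (not isolated)
Conditions: Zn dust (5 equiv), sat. aq NH4Cl–THF (1:4), 0 °C → rt
Reagents that add atoms: none
Why: Zinc insertion into the allylic C–Br bond and SE2′ protonation of the 2-carboxyallylzinc at C7 (reductive transposition known for Morita–Baylis–Hillman-type allylic bromides) restores the exo-methylene and delivers H on the open face of the planar butenolide (the H-6 face, opposite C5), setting H-7 cis to H-6 (C7 R, cis-lactone).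

**Step 5**
Reactants: 7 7-epi-dehydrocostus lactone
Product: 8 3α-hydroxy-7-epi-dehydrocostus lactone
Conditions: SeO2 (0.5 equiv), t-BuOOH (2 equiv), CH2Cl2, rt
Reagents that add atoms: selenium dioxide, O=[Se]=O; tert-butyl hydroperoxide, CC(C)(C)OO
Why: Sharpless-type SeO2 allylic hydroxylation (ene reaction then [2,3]-sigmatropic shift) of the ring A exo-methylene at its allylic CH2 (C3), as is known for dehydrocostus lactone itself, with O entering on the convex α-face (this carbinol centre is removed in step 6).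

**Step 6**
Reactants: 8 3α-hydroxy-7-epi-dehydrocostus lactone
Product: 9 7-epi-dehydrozaluzanin C
Conditions: Dess–Martin periodinane (1.3 equiv), CH2Cl2, rt
Reagents that add atoms: none
Why: Dess–Martin oxidation of the secondary allylic alcohol gives the α-methylene cyclopentanone under neutral conditions that leave the Michael acceptors and C5 untouched.

**Step 7**
Reactants: 9 7-epi-dehydrozaluzanin C
Product: 10 3-(tert-butyldimethylsilyloxy)guaia-2,4(15),10(14),11(13)-tetraen-12,6-olide (7-epi series)
Conditions: TBSOTf (1.2 equiv), Et3N (2 equiv), CH2Cl2, −78 → 0 °C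
Reagents that add atoms: tert-butyldimethylsilyl trifluoromethanesulfonate, CC(C)(C)[Si](C)(C)OS(=O)(=O)C(F)(F)F
Why: Soft enolisation can only go toward C2 (C4 is sp2), so a single silyl dienol ether forms and the α-methylene lactone is not touched.

**Step 8**
Reactants: 10 silyl dienol ether; 9 7-epi-dehydrozaluzanin C (3 equiv)
Product: 12 2-deoxy dimer (Diels–Alder adduct with C2–C4′ and C14–C15′ bonds and C1=C10), via dienone 11 (not isolated)
Conditions: Pd(OAc)2 (1.05 equiv relative to 10), MeCN, rt → 40 °C, 9 present from the start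
Reagents that add atoms: none
Why: Saegusa–Ito oxidation gives the cross-conjugated dienone 11, whose locked s-cis diene is trapped in situ by the enone exo-methylene of 9 in an intermolecular Diels–Alder reaction with "ortho" regiochemistry; the dienophile reacts on its H-5′ face (anti to C6′), which fixes the spiro centre C4′, and the endo adduct (H-2α) is drawn, its exo counterpart differing only at C2, which is re-set in step 9.

**Step 9**
Reactants: 12 2-deoxy dimer
Product: 14 target, via dienolate 13 (not isolated)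
Conditions: 2-{[2,3-bis(dicyclohexylamino)cycloprop-2-en-1-ylidene]amino}-3-phenylpropan-1-ol (10 mol %), (±)-3-phenyl-2-(phenylsulfonyl)oxaziridine (1.3 equiv), toluene–CH2Cl2, −40 °C
Reagents that add atoms: 3-phenyl-2-(phenylsulfonyl)oxaziridine, O=S(=O)(c1ccccc1)N1OC1c1ccccc1
Why: Proposed new method: the chiral cyclopropenimine Brønsted base with its hydrogen-bond-donating hydroxyl removes only the doubly activated tertiary H-2 (α to C3=O and allylic to C1=C10, several pK units more acidic than the C2′ methylene) to give the ion-paired cross-conjugated dienolate 13 with planar C2, and electrophilic O-transfer from the N-sulfonyloxaziridine then occurs at the α-carbon C2 rather than the γ-carbon C10 and on the α-face of ring A (cis to H-5, anti to C6 and to the pseudo-axial C3′ carbonyl arm of the spiro ring), the catalyst enantiomer being the one that reinforces this substrate bias, which sets the C2 carbinol centre without hydroperoxide anions or metal enolates that would attack the three Michael acceptors; the closest known reaction type is the organocatalytic α-hydroxylation of β-keto esters with oxaziridines or peroxides, not yet shown for an α-tertiary cross-conjugated ketone dienolate.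

**Compound list**
1 | dehydrocostus lactone (H-1α, H-5α, H-6β, H-7α; trans-lactone) | C=C1CC[C@H]2C(=C)CC[C@H]3C(=C)C(=O)O[C@@H]3[C@H]21 | starting material
2 | 11β,13-epoxy-11,13-dihydrodehydrocostus lactone (spiro-epoxide, O-11 β, anti to H-7α) | C=C1CC[C@H]2C(=C)CC[C@H]3[C@]4(CO4)C(=O)O[C@@H]3[C@H]21 | intermediate
3 | 13-bromo-11β-hydroxy-11,13-dihydrodehydrocostus lactone | C=C1CC[C@H]2C(=C)CC[C@H]3[C@](O)(CBr)C(=O)O[C@@H]3[C@H]21 | intermediate
4 | alkoxysulfurane of 3 (O-11 bound to SPh2[OC(CF3)2Ph]) | C=C1CC[C@H]2C(=C)CC[C@H]3[C@](OS(c4ccccc4)(c4ccccc4)OC(c4ccccc4)(C(F)(F)F)C(F)(F)F)(CBr)C(=O)O[C@@H]3[C@H]21 | intermediate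
5 | 13-bromoguaia-4(15),7(11),10(14)-trien-12,6-olide (H-1α, H-5α, H-6β) | C=C1CC[C@H]2C(=C)CCC3=C(CBr)C(=O)O[C@@H]3[C@H]21 | intermediate
6 | allylzinc bromide from 5 (C13–ZnBr) | C=C1CC[C@H]2C(=C)CCC3=C(C[Zn]Br)C(=O)O[C@@H]3[C@H]21 | intermediate
7 | 7-epi-dehydrocostus lactone (H-1α, H-5α, H-6β, H-7β; cis-lactone) | C=C1CC[C@H]2C(=C)CC[C@@H]3C(=C)C(=O)O[C@@H]3[C@H]21 | intermediate
8 | 3α-hydroxy-7-epi-dehydrocostus lactone (OH cis to H-1 and H-5) | C=C1[C@H](O)C[C@H]2C(=C)CC[C@@H]3C(=C)C(=O)O[C@@H]3[C@H]21 | intermediate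
9 | 7-epi-dehydrozaluzanin C (3-oxo; H-1α, H-5α, H-6β, H-7β) | C=C1C(=O)C[C@H]2C(=C)CC[C@@H]3C(=C)C(=O)O[C@@H]3[C@H]21 | intermediate
10 | 3-(tert-butyldimethylsilyloxy)guaia-2,4(15),10(14),11(13)-tetraen-12,6-olide (7-epi series) | C=C1C(O[Si](C)(C)C(C)(C)C)=C[C@H]2C(=C)CC[C@@H]3C(=C)C(=O)O[C@@H]3[C@H]21 | intermediate
11 | 3-oxoguaia-1,4(15),10(14),11(13)-tetraen-12,6-olide (H-5α, H-6β, H-7β) | C=C1C(=O)C=C2C(=C)CC[C@@H]3C(=C)C(=O)O[C@@H]3[C@H]21 | intermediate
12 | 2-deoxy dimer (H-2α, cis to H-5; C4′ bonded to C2 on the H-5′ face; both lactones cis) | C=C1C(=O)[C@@H]2C3=C(CC[C@@H]4C(=C)C(=O)O[C@@H]4[C@@H]13)CC[C@]21C(=O)C[C@H]2C(=C)CC[C@@H]3C(=C)C(=O)O[C@@H]3[C@H]21 | intermediate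
13 | dienolate of 12 (C2=C3–O⁻, ion pair with the protonated catalyst) | C=C1C([O-])=C2C3=C(CC[C@@H]4C(=C)C(=O)O[C@@H]4[C@@H]13)CC[C@]21C(=O)C[C@H]2C(=C)CC[C@@H]3C(=C)C(=O)O[C@@H]3[C@H]21 | intermediate
14 | CNP0269880.1 (2α-hydroxy dimer) | C=C1C(=O)[C@]2(O)C3=C(CC[C@@H]4C(=C)C(=O)O[C@@H]4[C@@H]13)CC[C@]21C(=O)C[C@H]2C(=C)CC[C@@H]3C(=C)C(=O)O[C@@H]3[C@H]21 | target

**Totals**
Total step count: 9. Longest linear sequence: 9 steps (1 → 14; compound 9 enters step 8 a second time as the dienophile).

**Three steps most likely to fail**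

Step 4 (zinc-mediated transposing protonation). The allylzinc may protonate at C13 to give the conjugated 13-methylbutenolide, or couple. The fallback sets out from 5 and comes back at 7. Bromide 5 is hydrolysed with Ag2O in aqueous acetone to 13-hydroxyguaia-4(15),7(11),10(14)-trien-12,6-olide F1. Under Myers conditions (PPh3, DEAD, 2-nitrobenzenesulfonylhydrazide, THF, −30 °C → rt) this gives the N-allyl-N-(2-nitrophenylsulfonyl)hydrazine F2. Loss of the arenesulfinic acid gives the allylic diazene F3, whose retro-ene loss of N2 delivers H to C7 intramolecularly on the H-6 face with the same 1,3-transposition. This path cannot give the 13-methyl isomer and yields 7.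

Step 8 (Saegusa oxidation and cross Diels–Alder). Homodimerisation of 11 or palladium-mediated side reactions of the exo-methylenes may dominate. The fallback sets out from 10 and comes back at 12. Treatment of 10 with PhSeCl (CH2Cl2, −78 °C) gives 2α-(phenylseleno)-7-epi-dehydrozaluzanin C F4. Oxidation with H2O2 and pyridine (CH2Cl2, 0 °C) in the presence of 9 (3 equiv) gives the selenoxide F5. Its syn-elimination with H-1 releases dienone 11 slowly and without metal, and 11 is trapped by 9 to give 12.

Step 9 (the proposed new hydroxylation). The hindered tertiary H-2 may be removed too slowly, the dienolate may add to a methylene lactone, or the face selectivity may be low. The fallback uses known chemistry, sets out from 12 and comes back at 14. Base-mediated aerobic α-hydroxylation under substrate control (Cs2CO3 0.2 equiv, P(OEt)3 2 equiv, O2 1 atm, DMSO–THF, 0 °C) gives the 2α-hydroperoxide of 12 F6, which the phosphite reduces in the same flask to 14.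

**Further compounds**
F1 | step 4 | 13-hydroxyguaia-4(15),7(11),10(14)-trien-12,6-olide | C=C1CC[C@H]2C(=C)CCC3=C(CO)C(=O)O[C@@H]3[C@H]21
F2 | step 4 | N-allyl-N-(2-nitrophenylsulfonyl)hydrazine of F1 (N on C13) | C=C1CC[C@H]2C(=C)CCC3=C(CN(N)S(=O)(=O)c4ccccc4[N+](=O)[O-])C(=O)O[C@@H]3[C@H]21
F3 | step 4 | allylic diazene (C13–N=NH) | C=C1CC[C@H]2C(=C)CCC3=C(CN=N)C(=O)O[C@@H]3[C@H]21
F4 | step 8 | 2α-(phenylseleno)-7-epi-dehydrozaluzanin C | C=C1C(=O)[C@H]([Se]c4ccccc4)[C@H]2C(=C)CC[C@@H]3C(=C)C(=O)O[C@@H]3[C@H]21
F5 | step 8 | selenoxide of F4 | C=C1C(=O)[C@H]([Se](=O)c4ccccc4)[C@H]2C(=C)CC[C@@H]3C(=C)C(=O)O[C@@H]3[C@H]21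
F6 | step 9 | 2α-hydroperoxide of 12 | C=C1C(=O)[C@]2(OO)C3=C(CC[C@@H]4C(=C)C(=O)O[C@@H]4[C@@H]13)CC[C@]21C(=O)C[C@H]2C(=C)CC[C@@H]3C(=C)C(=O)O[C@@H]3[C@H]21
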